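The C1–O bond of ring A is traced back to a C1–CHO bond. A Baeyer–Villiger (Dakin-type) oxidation moves ring A from the formyl carbon to oxygen and so installs the C1 oxygen in one operation. The step exploits the position of C1 between the aryloxy-bearing C2 and the bromine-bearing C6: this is the most acidic site of 1,4-dibromo-2-fluorobenzene (between F and Br), so a formyl group can be placed there, activate the C2 fluoride for metal-free displacement by 2,4-dibromophenoxide (ring B), and finally be exchanged for oxygen. The precursor is 3,6-dibromo-2-(2,4-dibromophenoxy)benzaldehyde, already carrying all four bromines.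

Key step: step 3

Remark: the target has no stereocentre and its diaryl ether axis rotates freely, so it is one achiral compound and no stereocontrol is needed; the transient stereocentres of 4 and 9 are racemic and are lost.

Step 1
Reactants: 1 1,4-dibromo-2-fluorobenzene; 2 N,N-dimethylformamide
Product: 5 3,6-dibromo-2-fluorobenzaldehyde, via (3,6-dibromo-2-fluorophenyl)lithium 3 (not isolated), via lithium (3,6-dibromo-2-fluorophenyl)(dimethylamino)methanolate 4 (not isolated)
Conditions: LDA (commercial solution, 1.1 equiv), THF, −78 °C; then DMF, −78 °C; aq. HCl quench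
Reagents that add atoms: N,N-dimethylformamide (compound 2), CN(C)C=O
Why: Directed ortho-metalation followed by formylation: the C–H flanked by fluorine and bromine is the most acidic site of 1, LDA at −78 °C should deprotonate it without bromine–lithium exchange, and the tetrahedral adduct 4 with DMF prevents over-addition and releases the aldehyde on acidic work-up.

Step 2
Reactants: 5 3,6-dibromo-2-fluorobenzaldehyde; 6 2,4-dibromophenol
Product: 8 3,6-dibromo-2-(2,4-dibromophenoxy)benzaldehyde, via potassium 2,4-dibromophenolate 7 (not isolated)
Conditions: K2CO3, DMAc (dry), 80 °C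
Reagents that add atoms: none
Why: Nucleophilic aromatic substitution (SNAr, addition–elimination): the C2 fluoride is ortho to the formyl group and flanked by bromine, fluoride is a far better SNAr leaving group than the C6 bromide that is also ortho to the aldehyde, and no metal is present, so all four C–Br bonds should survive.

Step 3
Reactants: 8 3,6-dibromo-2-(2,4-dibromophenoxy)benzaldehyde
Product: 10 3,6-dibromo-2-(2,4-dibromophenoxy)phenyl formate, via [3,6-dibromo-2-(2,4-dibromophenoxy)phenyl](hydroxy)methyl 3-chloroperoxybenzoate (Criegee adduct, racemic) 9 (not isolated)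
Conditions: mCPBA (2 equiv), CH2Cl2, 0 °C → 40 °C; aq. Na2S2O3 work-up, crude formate carried on
Reagents that add atoms: mCPBA (3-chloroperoxybenzoic acid), OOC(=O)c1cccc(Cl)c1
Why: The peracid adds to the formyl carbon to give the tetrahedral Criegee adduct 9, in which C1 of ring A, antiperiplanar to the O–O bond, shifts with its bonding pair from carbon to the proximal peroxide oxygen as 3-chlorobenzoate leaves, forming the C1–O bond as the aryl formate. The closest known reaction type is the Baeyer–Villiger (Dakin-type) oxidation of ortho-alkoxy- and ortho-aryloxybenzaldehydes to aryl formates. No ring is closed and no stereocentre remains, since the carbinol centre of 9 is transient. The selectivity needed is aryl over hydride migration (the latter would give the benzoic acid): the lone pair of the C2 aryloxy oxygen stabilises the positive charge building on the migrating ring, and the C2/C6 di-ortho substitution twists the formyl group out of conjugation, which raises the ground state and should favour the conformer with the ring anti to the O–O bond. The aryl bromides and the diaryl ether are inert to peracid, and the non-aqueous medium keeps the formate intact so that no free phenol meets the oxidant.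

Step 4
Reactants: 10 3,6-dibromo-2-(2,4-dibromophenoxy)phenyl formate
Product: 11 3,6-dibromo-2-(2,4-dibromophenoxy)phenol
Conditions: cat. HCl, MeOH, rt
Reagents that add atoms: none
Why: Acid-catalysed transesterification (methanolysis): aryl formates are among the most labile esters and should exchange with methanol at room temperature, while the diaryl ether and the four aryl bromides are untouched.

Compound list
1 | 1,4-dibromo-2-fluorobenzene | Fc1cc(Br)ccc1Br | starting material
2 | N,N-dimethylformamide | CN(C)C=O | starting material
3 | (3,6-dibromo-2-fluorophenyl)lithium | [Li]c1c(F)c(Br)ccc1Br | intermediate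
4 | lithium (3,6-dibromo-2-fluorophenyl)(dimethylamino)methanolate (racemic) | [Li+].[O-]C(N(C)C)c1c(F)c(Br)ccc1Br | intermediate
5 | 3,6-dibromo-2-fluorobenzaldehyde | O=Cc1c(F)c(Br)ccc1Br | intermediate
6 | 2,4-dibromophenol | Oc1ccc(Br)cc1Br | starting material
7 | potassium 2,4-dibromophenolate | [K+].[O-]c1ccc(Br)cc1Br | intermediate
8 | 3,6-dibromo-2-(2,4-dibromophenoxy)benzaldehyde | O=Cc1c(Br)ccc(Br)c1Oc1ccc(Br)cc1Br | intermediate
9 | [3,6-dibromo-2-(2,4-dibromophenoxy)phenyl](hydroxy)methyl 3-chloroperoxybenzoate (Criegee adduct, racemic) | OC(OOC(=O)c1cccc(Cl)c1)c1c(Br)ccc(Br)c1Oc1ccc(Br)cc1Br | intermediate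
10 | 3,6-dibromo-2-(2,4-dibromophenoxy)phenyl formate | O=COc1c(Br)ccc(Br)c1Oc1ccc(Br)cc1Br | intermediate
11 | 3,6-dibromo-2-(2,4-dibromophenoxy)phenol | Oc1c(Br)ccc(Br)c1Oc1ccc(Br)cc1Br | target

Total step count: 4
Longest linear sequence: 4 steps (1 → 5 → 8 → 10 → 11)

Steps most likely to fail

Step 3 (key step). Hydride migration in the Criegee adduct may compete with aryl migration and lead to over-oxidation to the carboxylic acid, or the peracid may add too slowly to the di-ortho-hindered carbonyl. The fallback removes the migrating hydride and sets out from 8. Addition of MeMgBr (THF, −78 → 0 °C; bromine–magnesium exchange is slow under these conditions) should give racemic 1-[3,6-dibromo-2-(2,4-dibromophenoxy)phenyl]ethan-1-ol F1. Dess–Martin oxidation should give 1-[3,6-dibromo-2-(2,4-dibromophenoxy)phenyl]ethan-1-one F2. Baeyer–Villiger oxidation with trifluoroperacetic acid (TFAA, urea·H2O2, Na2HPO4, CH2Cl2), in which aryl migrates in preference to methyl, should give 3,6-dibromo-2-(2,4-dibromophenoxy)phenyl acetate F3. Methanolysis (K2CO3, MeOH, then acid) returns to the route at 11.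

Step 2. The weakly nucleophilic, ortho-hindered phenoxide may displace the crowded fluoride only sluggishly, and forcing conditions may erode the chemoselectivity between the C2 fluoride and the C6 bromide or degrade the aldehyde. The fallback reverses the polarity of the ether formation and sets out from 5. Displacement of fluoride by the small nucleophile NaOMe (MeOH, rt to 40 °C) should give 3,6-dibromo-2-methoxybenzaldehyde F4. Demethylation with BBr3 (CH2Cl2, −78 → 0 °C) should give 3,6-dibromo-2-hydroxybenzaldehyde F5. Metal-free O-arylation of F5 (K2CO3, MeCN, 50 °C) with (2,4-dibromophenyl)(2,4,6-trimethoxyphenyl)iodonium tosylate F6 returns to the route at 8. F6 would be prepared in one pot from commercial 2,4-dibromo-1-iodobenzene, mCPBA, TsOH·H2O and 1,3,5-trimethoxybenzene; the trimethoxyphenyl group acts as the non-transferred ligand.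

Step 1. The ortho-bromo, ortho-fluoro aryllithium may equilibrate by halogen dance or lose lithium fluoride to an aryne before it is formylated, eroding regiochemical integrity. The fallback replaces the free aryllithium by an arylmagnesium species and sets out from 1. In an in situ trapping metalation, TMPLi is added to 1 and MgCl2 in THF at −78 °C, so that 3 is transmetalated as it forms to (3,6-dibromo-2-fluorophenyl)magnesium chloride F7, which should be positionally stable. Formylation with DMF (2) at −20 → 0 °C should give chloromagnesium (3,6-dibromo-2-fluorophenyl)(dimethylamino)methanolate F8, and acidic work-up returns to the route at 5.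

Further compounds
F1 | step 3 | 1-[3,6-dibromo-2-(2,4-dibromophenoxy)phenyl]ethan-1-ol (racemic) | CC(O)c1c(Br)ccc(Br)c1Oc1ccc(Br)cc1Br
F2 | step 3 | 1-[3,6-dibromo-2-(2,4-dibromophenoxy)phenyl]ethan-1-one | CC(=O)c1c(Br)ccc(Br)c1Oc1ccc(Br)cc1Br
F3 | step 3 | 3,6-dibromo-2-(2,4-dibromophenoxy)phenyl acetate | CC(=O)Oc1c(Br)ccc(Br)c1Oc1ccc(Br)cc1Br
F4 | step 2 | 3,6-dibromo-2-methoxybenzaldehyde | COc1c(Br)ccc(Br)c1C=O
F5 | step 2 | 3,6-dibromo-2-hydroxybenzaldehyde | O=Cc1c(O)c(Br)ccc1Br
F6 | step 2 | (2,4-dibromophenyl)(2,4,6-trimethoxyphenyl)iodonium 4-methylbenzenesulfonate | COc1cc(OC)c([I+]c2ccc(Br)cc2Br)c(OC)c1.Cc1ccc(cc1)S(=O)(=O)[O-]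
F7 | step 1 | (3,6-dibromo-2-fluorophenyl)magnesium chloride | Cl[Mg]c1c(F)c(Br)ccc1Br
F8 | step 1 | chloromagnesium (3,6-dibromo-2-fluorophenyl)(dimethylamino)methanolate (racemic) | CN(C)C(O[Mg]Cl)c1c(F)c(Br)ccc1Br
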